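# Proposed synthesis of CNP0128482.3 (compound 18) by cyclopropanol homoenolate ring closure

Conventions: ring atoms keep the numbers of the target throughout: C1 (quaternary, bears O1 and the CH2O carbon C7), C2, C3, C4=C5, C6; On is the oxygen on Cn. β is the ring face that carries O1 and O2, α the face that carries C7. Compound numbers 1–18 are those of the steps below.

Remark on the chemistry (assumption): the γ-hydroxy aldehyde needed for ring closure is taken to rest as its five-membered lactol and to reopen once it is deprotonated by the zinc reagent.

## Analysis of the target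

Compound 18 is a cyclohex-4-ene in which all four sp3 ring carbons carry oxygen and the quaternary C1 carries one further carbon, C7, so that apart from three benzoyl groups it is a C7 polyol. The stereocentres are C1, C2, C3 and C6 (all R): O1, O2 and O3 lie on the β face, whereas O6 lies on the α face together with C7, so the allylic oxygens O3 and O6 are trans across the C4=C5 double bond and O6 is trans to its neighbour O1. O3, O6 and O7 are benzoylated, while the tertiary O1 and the secondary O2 are free and cis, which is exactly the pair that one isopropylidene acetal can hold until the end. The benzoates are base-labile and can migrate (O3 to the cis O2, O6 to O7), both secondary esters are allylic and open to ionisation or SN2′ chemistry, and two eliminations would aromatise the ring, so strongly basic or ionising conditions are excluded late in the route. The difficulties are the fully substituted oxygenated C1, the trans-1,4 relation of O3 and O6, and the need to tell five oxygens apart. The route rests on one pattern: C6 and C3 are oxygenated carbons joined through C5–C4, which is a ketone at C6 whose β-carbon C4 is bonded to a carbinol C3. That is the product pattern of a homoenolate adding to an aldehyde; the latent homoenolate C6–C5–C4 is a cyclopropanol, which can be grown on a lactone carbonyl, and the remainder C6–C1–C2–C3 with cis O1/O2 is an erythronolactone.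

## Retrosynthetic reasoning

18 ⇒ 17 (acetal C–O bonds). The two hydroxyls that are free in 18 are O1 and O2. Cutting here means that one protecting group, present from the first compound on, covers exactly these two oxygens while O3, O6 and O7 are acylated. The forward step is an acid hydrolysis, placed last because only acid leaves a free hydroxyl next to a cis benzoate undisturbed.

17 ⇒ 16 ⇒ 15 (O7–acyl bond, then O7–Si bond). O7 cannot be an ester while organomagnesium and organozinc reagents are in use. It therefore travels as a silyl ether and is exchanged for the benzoate once all stereocentres are in place. The forward steps are a desilylation that does not move acyl groups and an acylation of the only free hydroxyl.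

15 ⇒ 14 ⇒ 13 (C6–O6 bond with inversion, then C6–H). O6 must end on the α face, trans to O1. Hydride reduction of the C6 ketone of 13 is expected to deliver hydrogen to the α face (anti to the C1–O1 bond, away from the acetal) and so to give the β alcohol 14. Rather than fight this preference, the plan uses it and forms the ester with inversion (Mitsunobu), which sets C6 and installs the benzoate in one operation. The forward reactions must give 1,2- and not 1,4-reduction, and substitution at C6 without allylic transposition.

13 ⇒ 12 ⇒ 11 (C4=C5 π bond; O3–acyl bond). The alkene is placed by dehydrogenating the C6 ketone. C1 has no hydrogen, so the ketone enolises only towards C5 and the double bond can only appear at C4=C5. O3 is acylated first so that the oxidant meets no free alcohol; the C3 ester is then already that of the target.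

11 ⇒ 10 ⇒ 9 ⇒ 8 (open form 7) (C3–C4 bond, ring closure). This is the strategic cut. Cleaving C3–C4 leaves oxygen in a natural position on both ends (aldehyde at C3, ketone at C6) and turns the carbocycle into the chain C3–C2–C1–C6, a four-carbon sugar lactone with its stereocentres in place. Cutting C1–C2 or C1–C6 would instead require the quaternary centre to be built during ring formation, and cutting at C4=C5 would need two separate vinyl additions. The price is umpoled reactivity at C4, which the cyclopropanol supplies: as zinc alkoxide 9 it opens to the β-zincated ketone 10, and C4 adds to the aldehyde. Because aldehyde and cyclopropanol are 1,4-related they should rest as lactol 8 rather than as open form 7, so the forward step starts from 8. It must achieve cyclopropane opening, six-ring closure in preference to ethyl transfer, and attack on the aldehyde face that places O3 cis to O2.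

8 ⇒ 6 ⇒ 4 + 5 (C6–C5 and C6–C4 bonds; oxidation level of C3). A cyclopropanol is the product of a Kulinkovich reaction of an ester with 5. Applied to lactone 4, it turns the carbonyl carbon into C6 with both CH2 groups attached and at the same time releases the ring oxygen as the C3 primary alcohol of 6, which then only needs oxidation. Two of the seven skeletal carbons and the latent nucleophile arrive in one step.

4 ⇒ 3 ⇒ 1 + 2 (C1–C7 bond). The last carbon is added as 2 to the enolate of 1. C1 becomes quaternary here, and its configuration is not a matter of selectivity: the five/five ring fusion must stay cis, so the new carbon can only take the place of the former hydrogen. Lactone 1 supplies C2 in the correct absolute configuration and the acetal that lasts to step 12.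

## Alternatives that were turned down

Alternative 1: enzymatic ipso,ortho-dihydroxylation.
- Disconnection: the C1–O1 and C2–O2 bonds are removed together, leading back to benzoic acid A1.
- Forward key step: a dioxygenase-expressing, dehydrogenase-deficient bacterial strain adds two oxygen atoms across C1–C2 of A1 and gives the cis-diol acid A2 as one enantiomer.
- For it: A2 has all seven carbons, the quaternary C1 and C2 correct, and a diene ready for oxygenation at C3 and C6. On step count and on stereocontrol at C1/C2 it is stronger than the chosen route.
- Against it: A2 comes from a fermentation with a special strain and is not a catalogue compound. It aromatises easily by dehydration or decarboxylation. The acid must be reduced to the C7 alcohol beside a diene. The diene must then take up O3 syn and O6 anti to the diol, a trans-1,4 addition (a [4+2] photooxygenation would give the cis pattern), and O3/O6/O7 must afterwards be told apart from O1/O2.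
- Comparison: the chosen route uses bench chemistry from purchasable materials and brings in O3 and O6 as alcohol and ketone, already distinguished and separately adjustable.

Alternative 2: boat Ireland–Claisen rearrangement.
- Disconnection: the C1–C6 bond, leading back to a six-membered lactone (carbonyl C7, ring oxygen on C4) that carries an (E)-enol ether C5=C6 on C4.
- Forward key step: the silyl ketene acetal of the lactone precursor of A3 rearranges through a ring-enforced boat transition state, forms C1–C6, moves the alkene to C4=C5 and gives acid A3.
- For it: C1 and C6 are created together with chirality transferred from C4, and the alkene is placed without passing through a ketone. On C6 it is stronger than the chosen route, which needs a reduction plus an inversion.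
- Against it: the lactone precursor of A3 needs a long carbohydrate-based sequence with a geometrically pure enol ether. The required enolate has an alkoxy group on its β-carbon C2 and can eliminate. In A3 the acetal spans O2/O3, so after its removal O3 must be benzoylated selectively beside O2. The acid still has to be reduced and two 4-methoxybenzyl ethers removed beside allylic esters.
- Comparison: more steps and more protecting-group traffic; the chosen route gets the O2/O3 differentiation for free from the O1/O2 acetal.

Alternative 3: ring expansion of a dibromocyclopropane.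
- Disconnection: the C6–O6 bond and, in the forward sense, the C4–C6 bond of a 6,6-dibromobicyclo[3.1.0]hexane.
- Forward key step: a silver salt removes the endo bromide while the cyclopropane opens to a 2-bromocyclohexenyl cation, which the C7 benzoate captures at C6 from its own face; hydrolysis gives A4 (its acyl-shifted isomer converges).
- For it: O6 is delivered intramolecularly from C7 and is therefore necessarily cis to it, a cleaner answer to the C6 problem than the reduction/inversion pair used here. The alkene appears at C4=C5.
- Against it: the bicyclic precursor of A4, with quaternary C1, must first be made from a carbohydrate over many steps and cyclopropanated on the right face. A4 carries a vinyl bromide at C5 that must be reduced off beside allylic esters. The acetal again spans O2/O3, with the same late differentiation problem, and O1 needs its own silyl group.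
- Comparison: the chosen route reaches the six-membered ring in five steps and keeps the acetal where the free diol of the target is; in exchange it accepts an intermolecular inversion at C6.

Key step: step 5

## Route

Step 1
Reactants: 1 2,3-O-isopropylidene-D-erythronolactone; 2 formaldehyde (monomer)
Product: 3 2-C-(hydroxymethyl)-2,3-O-isopropylidene-D-erythronolactone
Conditions: LiN(iPr)2 (1.1 equiv), THF, −78 °C; then 2 (gas, from cracked paraformaldehyde), −78 → −40 °C; aq. NH4Cl
Reagents that add atoms: none
Why: Aldol hydroxymethylation of a lithium lactone enolate; the enolate should survive at −78 °C because the C2–O2 bond of the dioxolane lies near the nodal plane of the enolate π system, the same reason tartrate acetonide enolates can be alkylated. C1 becomes quaternary with 2 entering on the convex face, because the five/five ring fusion can only be cis, so the new carbon takes the place of the former hydrogen.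

Step 2
Reactants: 3 2-C-(hydroxymethyl)-2,3-O-isopropylidene-D-erythronolactone
Product: 4 2-C-[(tert-butyldimethylsilyloxy)methyl]-2,3-O-isopropylidene-D-erythronolactone
Conditions: TBSCl, imidazole, DMF, 0 °C → rt
Reagents that add atoms: tert-butyldimethylsilyl chloride (TBSCl), CC(C)(C)[Si](C)(C)Cl
Why: Silyl ether formation at the neopentyl primary alcohol; O7 must pass Grignard, zinc alkyl, oxidant and hydride, which an ester at this position would not.

Step 3
Reactants: 4 2-C-[(tert-butyldimethylsilyloxy)methyl]-2,3-O-isopropylidene-D-erythronolactone; 5 ethylmagnesium bromide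
Product: 6 1-[(4R,5R)-4-[(tert-butyldimethylsilyloxy)methyl]-5-(hydroxymethyl)-2,2-dimethyl-1,3-dioxolan-4-yl]cyclopropan-1-ol
Conditions: 5 (3 equiv, slow addition), Ti(OiPr)4 (0.5 equiv), THF, 0 °C → rt; aq. NH4Cl
Reagents that add atoms: none
Why: Kulinkovich cyclopropanation of a lactone: the titanacyclopropane formed from two equivalents of 5 inserts the lactone carbonyl and contracts to the cyclopropanol (C6 with C5 and C4), releasing the ring oxygen as the C3 primary alkoxide. No stereocentre is touched, and silyl ether and acetal are inert to the reagents.

Step 4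
Reactants: 6 1-[(4R,5R)-4-[(tert-butyldimethylsilyloxy)methyl]-5-(hydroxymethyl)-2,2-dimethyl-1,3-dioxolan-4-yl]cyclopropan-1-ol
Product: 8 7-C-[(tert-butyldimethylsilyloxy)methyl]-6,7-O-isopropylidene-4-oxaspiro[2.4]heptane-5,6,7-triol (lactol of 7; both anomers), via cyclopropanol aldehyde 7 (not isolated)
Conditions: (COCl)2 (1.2 equiv), DMSO, CH2Cl2, −78 °C; Et3N, −78 → 0 °C
Reagents that add atoms: none
Why: Swern oxidation takes the primary alcohol to the aldehyde without metal oxidants or acid, which would open the cyclopropanol; the tertiary cyclopropanol itself cannot be oxidised. The γ-hydroxy aldehyde 7 should close to the furanose-type lactol 8, cis-fused to the dioxolane, which stores the aldehyde in a stable form; a near-stoichiometric amount of oxidant avoids further oxidation to the lactone.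

Step 5
Reactants: 8 7-C-[(tert-butyldimethylsilyloxy)methyl]-6,7-O-isopropylidene-4-oxaspiro[2.4]heptane-5,6,7-triol
Product: 11 (3aR,7R,7aR)-3a-[(tert-butyldimethylsilyloxy)methyl]-7-hydroxy-2,2-dimethylhexahydro-1,3-benzodioxol-4-one (C6 ketone/3β-hydroxyl in target numbering), via ethylzinc cyclopropoxide 9 (not isolated), via ethylzinc homoenolate 10 (not isolated)
Conditions: Et2Zn (2.5 equiv), toluene/THF 4:1, 0 → 45 °C; aq. NH4Cl
Reagents that add atoms: none
Why: Proposed new method: Et2Zn deprotonates the lactol, whose zinc alkoxide opens to the aldehyde and the zinc cyclopropoxide 9; strain-driven cleavage of a C6–CH2 bond (the two are equivalent) gives the β-zincated ketone 10, whose carbon C4 adds to the C3 aldehyde. The closest known chemistry is the generation of zinc homoenolates from cyclopropanols with Et2Zn and their addition to aldehydes between two molecules; the ring-closing version is not established. The closure is 6-exo-trig and gives the cyclohexanone ring; attack through the oxygenated carbon of an enolised homoenolate would give a four-membered ring and is not expected to compete. C3 is the only new stereocentre and is controlled by the cis-fused dioxolane: in the chair with O1 axial, C7 equatorial and the forming C3–C4 bond anti to C2–O2, both aldehyde faces are still geometrically open, and a divalent zinc centre bridging the aldehyde oxygen with O1 and O2 should hold the carbonyl oxygen on the β face, so that O3 ends cis to O2. The step therefore needs this facial selectivity, for which the weakly coordinating solvent is chosen, and chemoselectivity for ring opening over ethyl transfer. The lactol keeps the concentration of free aldehyde low, and excess Et2Zn removes proton sources that would quench 10 to the ethyl ketone.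

Step 6
Reactants: 11 (3aR,7R,7aR)-3a-[(tert-butyldimethylsilyloxy)methyl]-7-hydroxy-2,2-dimethylhexahydro-1,3-benzodioxol-4-one
Product: 12 (3aR,7R,7aR)-7-benzoyloxy-3a-[(tert-butyldimethylsilyloxy)methyl]-2,2-dimethylhexahydro-1,3-benzodioxol-4-one
Conditions: BzCl, pyridine, DMAP (cat.), CH2Cl2, 0 °C → rt
Reagents that add atoms: benzoyl chloride, O=C(Cl)c1ccccc1
Why: DMAP-catalysed acylation of the only free hydroxyl; it puts the final ester on O3 and removes the one group that the oxidant of step 7 would attack.

Step 7
Reactants: 12 (3aR,7R,7aR)-7-benzoyloxy-3a-[(tert-butyldimethylsilyloxy)methyl]-2,2-dimethylhexahydro-1,3-benzodioxol-4-one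
Product: 13 (3aR,7R,7aR)-7-benzoyloxy-3a-[(tert-butyldimethylsilyloxy)methyl]-2,2-dimethyl-7,7a-dihydro-1,3-benzodioxol-4(3aH)-one (C4=C5–C6=O enone in target numbering)
Conditions: IBX (2.5 equiv), toluene/DMSO 2:1, 70 °C
Reagents that add atoms: none
Why: IBX dehydrogenation of a ketone to its enone; C6 can enolise only towards C5 because C1 is quaternary, so the alkene can form only at C4=C5. Silyl ether, acetal and benzoate tolerate the reagent.

Step 8
Reactants: 13 (3aR,7R,7aR)-7-benzoyloxy-3a-[(tert-butyldimethylsilyloxy)methyl]-2,2-dimethyl-7,7a-dihydro-1,3-benzodioxol-4(3aH)-one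
Product: 14 3-O-benzoyl-7-O-(tert-butyldimethylsilyl)-1,2-O-isopropylidene-1-C-(hydroxymethyl)cyclohex-4-ene-1β,2β,3β,6β-tetrol (free 6β-hydroxyl)
Conditions: NaBH4, CeCl3·7H2O, MeOH, −78 °C
Reagents that add atoms: none
Why: Luche reduction gives 1,2-reduction of the enone and leaves the benzoate alone at −78 °C. Hydride should add to the α face, anti to the pseudoaxial C1–O1 bond and away from the dioxolane (polar Felkin–Anh control, the usual result for cyclohexenones with an α-oxygen in a cis-fused acetal; C7 is pseudoequatorial and does not screen that face). This gives the 6β alcohol, the epimer that step 9 is designed to use.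

Step 9
Reactants: 14 3-O-benzoyl-7-O-(tert-butyldimethylsilyl)-1,2-O-isopropylidene-1-C-(hydroxymethyl)cyclohex-4-ene-1β,2β,3β,6β-tetrol
Product: 15 3,6-di-O-benzoyl-7-O-(tert-butyldimethylsilyl)-1,2-O-isopropylidene-1-C-(hydroxymethyl)cyclohex-4-ene-1β,2β,3β,6α-tetrol
Conditions: PhCO2H, PPh3, DIAD, THF, 0 °C → rt
Reagents that add atoms: benzoic acid, O=C(O)c1ccccc1
Why: Mitsunobu esterification: the carboxylate displaces the oxyphosphonium group with inversion, which places O6 on the α face (cis to C7, trans to O1) and installs the ester at once. Elimination is impossible (C1 quaternary, C5 vinylic), and inversion of cis-4-acyloxycyclohex-2-enols under these conditions is a well-used reaction type.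

Step 10
Reactants: 15 3,6-di-O-benzoyl-7-O-(tert-butyldimethylsilyl)-1,2-O-isopropylidene-1-C-(hydroxymethyl)cyclohex-4-ene-1β,2β,3β,6α-tetrol
Product: 16 3,6-di-O-benzoyl-1,2-O-isopropylidene-1-C-(hydroxymethyl)cyclohex-4-ene-1β,2β,3β,6α-tetrol (free C7 hydroxyl)
Conditions: HF·pyridine, pyridine/THF, 0 °C → rt
Reagents that add atoms: none
Why: Fluoride cleavage of the primary silyl ether under buffered, non-basic conditions that keep the acetal and do not promote O6 to O7 acyl migration; such a shift would in any case be repaired by step 11.

Step 11
Reactants: 16 3,6-di-O-benzoyl-1,2-O-isopropylidene-1-C-(hydroxymethyl)cyclohex-4-ene-1β,2β,3β,6α-tetrol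
Product: 17 3,6,7-tri-O-benzoyl-1,2-O-isopropylidene-1-C-(hydroxymethyl)cyclohex-4-ene-1β,2β,3β,6α-tetrol
Conditions: BzCl, pyridine, DMAP (cat.), CH2Cl2, 0 °C → rt
Reagents that add atoms: benzoyl chloride, O=C(Cl)c1ccccc1
Why: Acylation of the only free hydroxyl; O1 and O2 are still tied up in the acetal, so no selectivity is required.

Step 12
Reactants: 17 3,6,7-tri-O-benzoyl-1,2-O-isopropylidene-1-C-(hydroxymethyl)cyclohex-4-ene-1β,2β,3β,6α-tetrol
Product: 18 [(1R,2R,5R,6R)-2,5-bis(benzoyloxy)-1,6-dihydroxycyclohex-3-en-1-yl]methyl benzoate (the target; 1R,2R,3R,6R in the numbering used here)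
Conditions: TFA/H2O 9:1, 0 °C → rt
Reagents that add atoms: none
Why: Acid hydrolysis of the isopropylidene acetal frees O1 and O2; acid is used for the last step because the new C2 hydroxyl is cis to the C3 benzoate and would take part in acyl migration under base. No stereocentre is affected.

## Compound list

1 | 2,3-O-isopropylidene-D-erythronolactone, (3aR,6aR)-2,2-dimethyldihydrofuro[3,4-d][1,3]dioxol-4(3aH)-one | O=C1OC[C@H]2OC(C)(C)O[C@@H]12 | starting material
2 | formaldehyde (monomer, from paraformaldehyde) | C=O | starting material
3 | 2-C-(hydroxymethyl)-2,3-O-isopropylidene-D-erythronolactone, (3aR,6aR)-3a-(hydroxymethyl)-2,2-dimethyldihydrofuro[3,4-d][1,3]dioxol-4(3aH)-one | O=C1OC[C@H]2OC(C)(C)O[C@@]12CO | intermediate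
4 | 2-C-[(tert-butyldimethylsilyloxy)methyl]-2,3-O-isopropylidene-D-erythronolactone | O=C1OC[C@H]2OC(C)(C)O[C@@]12CO[Si](C)(C)C(C)(C)C | intermediate
5 | ethylmagnesium bromide | CC[Mg]Br | starting material
6 | 1-[(4R,5R)-4-[(tert-butyldimethylsilyloxy)methyl]-5-(hydroxymethyl)-2,2-dimethyl-1,3-dioxolan-4-yl]cyclopropan-1-ol | OC[C@H]1OC(C)(C)O[C@@]1(CO[Si](C)(C)C(C)(C)C)C1(O)CC1 | intermediate
7 | (4S,5R)-5-[(tert-butyldimethylsilyloxy)methyl]-5-(1-hydroxycyclopropyl)-2,2-dimethyl-1,3-dioxolane-4-carbaldehyde (open-chain cyclopropanol aldehyde) | O=C[C@H]1OC(C)(C)O[C@@]1(CO[Si](C)(C)C(C)(C)C)C1(O)CC1 | intermediate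
8 | 7-C-[(tert-butyldimethylsilyloxy)methyl]-6,7-O-isopropylidene-4-oxaspiro[2.4]heptane-5,6,7-triol (lactol of 7, both anomers) | OC1OC2(CC2)[C@]3(CO[Si](C)(C)C(C)(C)C)OC(C)(C)O[C@H]13 | intermediate
9 | ethylzinc alkoxide of 7 (zinc on the cyclopropanol oxygen, free aldehyde at C3) | O=C[C@H]1OC(C)(C)O[C@@]1(CO[Si](C)(C)C(C)(C)C)C1(O[Zn]CC)CC1 | intermediate
10 | ethylzinc homoenolate (ethylzinc on C4, ketone at C6, aldehyde at C3) | O=C[C@H]1OC(C)(C)O[C@@]1(CO[Si](C)(C)C(C)(C)C)C(=O)CC[Zn]CC | intermediate
11 | (3aR,7R,7aR)-3a-[(tert-butyldimethylsilyloxy)methyl]-7-hydroxy-2,2-dimethylhexahydro-1,3-benzodioxol-4-one (C6 ketone, 3β-hydroxyl) | O=C1CC[C@@H](O)[C@H]2OC(C)(C)O[C@@]12CO[Si](C)(C)C(C)(C)C | intermediate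
12 | (3aR,7R,7aR)-7-benzoyloxy-3a-[(tert-butyldimethylsilyloxy)methyl]-2,2-dimethylhexahydro-1,3-benzodioxol-4-one | O=C1CC[C@@H](OC(=O)c3ccccc3)[C@H]2OC(C)(C)O[C@@]12CO[Si](C)(C)C(C)(C)C | intermediate
13 | (3aR,7R,7aR)-7-benzoyloxy-3a-[(tert-butyldimethylsilyloxy)methyl]-2,2-dimethyl-7,7a-dihydro-1,3-benzodioxol-4(3aH)-one (enone) | O=C1C=C[C@@H](OC(=O)c3ccccc3)[C@H]2OC(C)(C)O[C@@]12CO[Si](C)(C)C(C)(C)C | intermediate
14 | 3-O-benzoyl-7-O-(tert-butyldimethylsilyl)-1,2-O-isopropylidene-1-C-(hydroxymethyl)cyclohex-4-ene-1β,2β,3β,6β-tetrol | O[C@H]1C=C[C@@H](OC(=O)c3ccccc3)[C@H]2OC(C)(C)O[C@@]12CO[Si](C)(C)C(C)(C)C | intermediate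
15 | 3,6-di-O-benzoyl-7-O-(tert-butyldimethylsilyl)-1,2-O-isopropylidene-1-C-(hydroxymethyl)cyclohex-4-ene-1β,2β,3β,6α-tetrol | O=C(O[C@@H]1C=C[C@@H](OC(=O)c3ccccc3)[C@H]2OC(C)(C)O[C@@]12CO[Si](C)(C)C(C)(C)C)c4ccccc4 | intermediate
16 | 3,6-di-O-benzoyl-1,2-O-isopropylidene-1-C-(hydroxymethyl)cyclohex-4-ene-1β,2β,3β,6α-tetrol | O=C(O[C@@H]1C=C[C@@H](OC(=O)c3ccccc3)[C@H]2OC(C)(C)O[C@@]12CO)c4ccccc4 | intermediate
17 | 3,6,7-tri-O-benzoyl-1,2-O-isopropylidene-1-C-(hydroxymethyl)cyclohex-4-ene-1β,2β,3β,6α-tetrol | O=C(O[C@@H]1C=C[C@@H](OC(=O)c3ccccc3)[C@H]2OC(C)(C)O[C@@]12COC(=O)c5ccccc5)c4ccccc4 | intermediate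
18 | [(1R,2R,5R,6R)-2,5-bis(benzoyloxy)-1,6-dihydroxycyclohex-3-en-1-yl]methyl benzoate (CNP0128482.3) | O=C(OC[C@@]1(O)[C@H](O)[C@H](OC(=O)c2ccccc2)C=C[C@H]1OC(=O)c1ccccc1)c1ccccc1 | target

## Step count and least certain steps

Total step count: 12. Longest linear sequence: 12 steps (1 → 18; the route is fully linear).

Step 5 (key step, the one step without direct precedent).
- What may go wrong: protonolysis of the C4–Zn bond of 10 before it reaches the aldehyde, after which the ethyl ketone can close by aldol through C5 to a five-membered ring; ethyl transfer from Et2Zn to the aldehyde; epimerisation at C2 or β-elimination of O1 from the aldehyde; and attack on the other aldehyde face if the zinc is not held by O1/O2, since both faces are sterically accessible and only chelation separates them.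
- Fallback by known reactions, moving ring closure from C3–C4 to C4=C5: it sets out from lactol 8. CH2=CHMgBr (THF, 0 °C) adds to the open form of 8, anti to C2–O2 (Felkin–Anh, the same C3 configuration as in 11), to give allylic alcohol F1. BzCl/pyridine acylates the secondary hydroxyl beside the tertiary cyclopropanol to give benzoate F2. NBS opens the cyclopropanol to β-bromo ketone F3, and Et3N eliminates HBr to vinyl ketone F4. Ring-closing metathesis with the second-generation Hoveyda–Grubbs catalyst closes C4=C5 and returns to the route at enone 13.
- If the zinc closure works but with the opposite facial sense, the run from 8 gives the C3-epimeric hydroxy ketone F5, which is esterified with inversion (PhCO2H, PPh3, DIAD) instead of with retention and rejoins the route at 12.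

Step 3 (Kulinkovich reaction on an α-quaternary lactone).
- What may go wrong: slow insertion of the hindered carbonyl into the titanacyclopropane, so that plain Grignard addition (ethyl ketone, tertiary alcohol) takes over.
- Fallback, building the cyclopropane by carbenoid addition to an enol ether: it sets out from 4. MeLi (1 equiv, THF, −78 °C) gives methyl hemiketal F6. LiN(iPr)2 (2.2 equiv)/TMSCl traps the open-chain form as bis-silyl enol ether F7. Simmons–Smith cyclopropanation (Et2Zn, CH2I2) gives siloxycyclopropane F8, and K2CO3/MeOH removes both trimethylsilyl groups to return at 6.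

Step 8 (facial selectivity of the enone reduction).
- What may go wrong: low or reversed selectivity, because C1 is fully substituted and trivalent cerium could chelate O1 and O6, which would steer hydride to the β face.
- Fallback, reagent control and retentive acylation instead of substrate control and inversion: it sets out from 13. Corey–Bakshi–Shibata reduction with the (S)-methyl oxazaborolidine and catecholborane (toluene, −78 °C), with the quaternary C1 as the large group, should give 6α-alcohol F9; BzCl/pyridine/DMAP returns to the route at 15. The two C6 epimers thus converge on 15, one by Mitsunobu esterification and the other by plain acylation.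

Step 9 (Mitsunobu inversion next to a quaternary centre).
- What may go wrong: slow SN2 at the neopentyl-like C6, allowing SN2′ entry at C4, participation of the C3 benzoate, or ion-pair return with retention.
- Fallback, intramolecular delivery of oxygen from C7: it sets out from 14. HF·pyridine gives diol F10, and BzCl (1 equiv, pyridine, −30 °C) gives primary benzoate F11. Tf2O/pyridine gives triflate F12. On warming with aqueous NaHCO3, the carbonyl oxygen of the C7 benzoate displaces the triflate from the α face through a six-membered acyloxonium ion; its hydrolysis gives 16 together with the acyl-shifted hydroxy ester F13. Benzoylation of the mixture returns to the route at 17.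

Step 1 (aldol of the lactone enolate).
- What may go wrong: β-elimination of O2 from the enolate, self-condensation, retro-aldol during work-up, or poor capture of gaseous 2.
- Fallback, hydroxymethylation at the aldehyde oxidation level under carbonate base: it sets out from 1. iBu2AlH (CH2Cl2, −78 °C) gives lactol F14. Aqueous 2 with K2CO3 in MeOH at 65 °C effects a crossed aldol through the open-chain aldehyde, which re-closes to the cis-fused hydroxymethyl lactol F15. Ag2CO3 on Celite (toluene, reflux) oxidises the lactol selectively and returns to the route at 3.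

## Further compounds

F1 | step 5 | (C3 β-OH) allylic alcohol from vinyl addition to 8: 1-[(4R,5R)-4-[(tert-butyldimethylsilyloxy)methyl]-5-(1-hydroxyprop-2-enyl)-2,2-dimethyl-1,3-dioxolan-4-yl]cyclopropan-1-ol | C=C[C@@H](O)[C@H]1OC(C)(C)O[C@@]1(CO[Si](C)(C)C(C)(C)C)C1(O)CC1
F2 | step 5 | C3 benzoate of F1 | C=C[C@@H](OC(=O)c2ccccc2)[C@H]1OC(C)(C)O[C@@]1(CO[Si](C)(C)C(C)(C)C)C1(O)CC1
F3 | step 5 | β-bromo ketone from ring opening of F2 (C6 ketone, bromide on C4) | C=C[C@@H](OC(=O)c2ccccc2)[C@H]1OC(C)(C)O[C@@]1(CO[Si](C)(C)C(C)(C)C)C(=O)CCBr
F4 | step 5 | vinyl ketone diene for ring-closing metathesis | C=C[C@@H](OC(=O)c2ccccc2)[C@H]1OC(C)(C)O[C@@]1(CO[Si](C)(C)C(C)(C)C)C(=O)C=C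
F5 | step 5 | C3 epimer of 11 (3α-hydroxyl) | O=C1CC[C@H](O)[C@H]2OC(C)(C)O[C@@]12CO[Si](C)(C)C(C)(C)C
F6 | step 3 | methyl hemiketal from MeLi addition to 4 | CC1(O)OC[C@H]2OC(C)(C)O[C@@]12CO[Si](C)(C)C(C)(C)C
F7 | step 3 | bis-trimethylsilyl compound: 2-siloxypropene at C6 and trimethylsilyl ether at O3 | C=C(O[Si](C)(C)C)[C@]1(CO[Si](C)(C)C(C)(C)C)OC(C)(C)O[C@@H]1CO[Si](C)(C)C
F8 | step 3 | 1-(trimethylsiloxy)cyclopropane with trimethylsilyl ether at O3 | C[Si](C)(C)OC1(CC1)[C@]2(CO[Si](C)(C)C(C)(C)C)OC(C)(C)O[C@@H]2CO[Si](C)(C)C
F9 | step 8 | C6 epimer of 14 (free 6α-hydroxyl) | O[C@@H]1C=C[C@@H](OC(=O)c3ccccc3)[C@H]2OC(C)(C)O[C@@]12CO[Si](C)(C)C(C)(C)C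
F10 | step 9 | 3-O-benzoyl-1,2-O-isopropylidene 6β,7-diol | O[C@H]1C=C[C@@H](OC(=O)c3ccccc3)[C@H]2OC(C)(C)O[C@@]12CO
F11 | step 9 | 3,7-di-O-benzoyl-1,2-O-isopropylidene 6β-alcohol | O[C@H]1C=C[C@@H](OC(=O)c3ccccc3)[C@H]2OC(C)(C)O[C@@]12COC(=O)c4ccccc4
F12 | step 9 | 6β-trifluoromethanesulfonate of F11 | O=S(=O)(O[C@H]1C=C[C@@H](OC(=O)c3ccccc3)[C@H]2OC(C)(C)O[C@@]12COC(=O)c4ccccc4)C(F)(F)F
F13 | step 9 | 3,7-di-O-benzoyl-1,2-O-isopropylidene 6α-alcohol (acyl-shifted isomer of 16) | O[C@@H]1C=C[C@@H](OC(=O)c3ccccc3)[C@H]2OC(C)(C)O[C@@]12COC(=O)c4ccccc4
F14 | step 1 | 2,3-O-isopropylidene-D-erythrofuranose (both anomers) | OC1OC[C@H]2OC(C)(C)O[C@@H]12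
F15 | step 1 | 2-C-(hydroxymethyl)-2,3-O-isopropylidene-D-erythrofuranose (both anomers) | OC1OC[C@H]2OC(C)(C)O[C@@]12CO
A1 | alternative 1 | benzoic acid | O=C(O)c1ccccc1
A2 | alternative 1 | (1S,2R)-1,2-dihydroxycyclohexa-3,5-diene-1-carboxylic acid | O=C(O)[C@@]1(O)[C@H](O)C=CC=C1
A3 | alternative 2 | 1,6-bis(4-methoxybenzyloxy)-2,3-O-isopropylidenecyclohex-4-ene-1-carboxylic acid (target numbering) | OC(=O)[C@@]1(OCc2ccc(OC)cc2)[C@@H]2OC(C)(C)O[C@@H]2C=C[C@H]1OCc1ccc(OC)cc1
A4 | alternative 3 | 6-O-benzoyl-5-bromo-2,3-O-isopropylidene-1-O-triethylsilyl-1-C-(hydroxymethyl)cyclohex-4-ene-1,2,3,6-tetrol (target numbering) | OC[C@@]1(O[Si](CC)(CC)CC)[C@@H]2OC(C)(C)O[C@@H]2C=C(Br)[C@H]1OC(=O)c1ccccc1
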